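# Proposed total synthesis of CNP0172909.1 by twofold flavanone ring contraction and decarboxylative arylation

Locants: unprimed atoms (O1, C2, C3, C3a–C7a) belong to the dihydrobenzofuran that carries the styryl arm (benzo ring A). Primed atoms (O1', C2', C3', C3a'–C7a') belong to the dihydrobenzofuran that carries the 7'-hydroxyl (benzo ring C).

## The problem

The target is a stilbenoid trimer with seven free phenols. Two trans-2,3-diaryl-2,3-dihydrobenzofurans are joined by one sp3–sp2 bond, C3–C5', and ring A carries an (E)-4-hydroxystyryl arm at C4, next to that junction. There are four stereocentres in two trans pairs, C2/C3 (S,S) and C2'/C3' (R,R). Within each pair the oxygen-bearing carbon can direct its neighbour, because trans is favoured kinetically and thermodynamically. The two pairs are separated by ring C and cannot control each other, so each needs its own absolute control. The styryl group sits meta to both oxygens of ring A and cannot be introduced by electrophilic substitution, and C5' of ring C lies para to O1'. The free compound is fragile. The 4-hydroxyphenyl groups on C2 and C2' make the benzylic C–O bonds ionisable under acid, the stilbene can cyclise under acid onto the electron-rich ring C that stands beside it, and it isomerises in light. The enabling feature is that O1', C2' with its aryl group and the benzo ring C are the O1, C2 and benzo ring of a 2-arylchroman-4-one. If ring carbon C3a' shifts from the carbonyl carbon to the neighbouring CH2, the pyranone contracts to the dihydrofuran and the carbonyl carbon is left on C3' as a carboxylate. That carboxylate is the leaving group through which the C3' aryl group can be brought in. Ring A with O1, C2 and a C4 substituent has the same relation to a 5-substituted flavanone.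

## Retrosynthesis

**Phenol protection (31 from 30 from 29).** Only O–S and O–CH3 bonds are cut. The three 4-hydroxyphenyl groups are carried as methanesulfonates and the four remaining phenols as methyl ethers. The sulfonate is chosen over an ether because it withdraws electron density. It makes the C2 aryl group a poor migrating group in the contraction, and it suppresses ionisation of the benzylic C–O bonds and protonation of the stilbene when the methyl ethers are cleaved with BBr3 (29 to 30). It falls to hydroxide in the last step (30 to 31), where the trans rings are the stable isomers. The methyl ethers come with cheap starting materials and keep the migrating benzo rings electron-rich.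

**Stilbene (29 from 25 and 28).** The C4–vinyl bond is cut to aryl chloride 25 and 4-ethenylphenyl methanesulfonate 28 (Mizoroki–Heck). A Wittig approach would need a formyl group at C4, which cannot be carried through the contraction. Chlorine is chosen over bromine or a triflate because it must pass two nickel-catalysed couplings untouched. Late installation keeps the alkene away from the iodane, from light and from radical intermediates. The forward reaction must find a hindered C–Cl bond and leave three aryl sulfonates alone.

**C3'–aryl bond (25 from 20 and 21).** The 3,5-dimethoxyphenyl group is removed from C3', which leaves carboxylic acid 20 and 1-bromo-3,5-dimethoxybenzene 21. In the forward sense 20 is activated as N-acyloxyphthalimide 22 and coupled under nickel catalysis with arylzinc 24 (from 21 through Grignard reagent 23). The step must deliver the aryl group trans to the C2' aryl group. It is placed after the fragment union so that no aryl bromide is present when arylzinc and low-valent nickel meet.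

**C3–C5' bond (20 from 19; 19 from 18 and 9).** Cutting the bond between the two halves gives acid 18 (ring A half) and bromo ester 9 (ring C half); hydrolysis of the remaining ester in 19 gives 20. Both halves are enantiopure products of the same ring contraction, so the union joins two finished stereochemical units and no diastereomer problem arises between them. The forward reaction is a decarboxylative arylation under iridium photoredox and nickel catalysis. It must place ring C trans to the C2 aryl group and must react at C–Br and not at C–Cl.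

**Ring contraction (9 from 7; 17 from 15; 18 from 17).** The C3'–C3a' bond of 9 is traced back to the C4–C4a bond of flavanone 7, and likewise 17 to 15. Carbene C–H insertion or a [4+1] route to the dihydrofuran would need separate solutions for absolute configuration and for the C3 handle. The flavanone route takes C2 from a catalytic asymmetric step and delivers the ring, the trans relationship and the carboxyl handle in one operation. The precursor is a simple ketone with one stereocentre. The reaction must make the ring carbon migrate in preference to the C2 aryl group.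

**Flavanones (7 from 4 and 6; 15 from 14 and 6).** The C2–aryl bond is cut to chromones 4 and 14 and boronic acid 6. Enantioselective conjugate addition under divalent palladium with the two enantiomers of a pyridine–oxazoline ligand gives the 2R and the 2S series from achiral, planar precursors. Chalcone cyclisation was set aside because flavanones made that way racemise through ring opening.

**Chromones and small reagents (4 from 2 from 1; 14 from 12 from 10; 6 from 5; 28 from 26).** The pyranone C2 carbon is cut back to the methyl ketones 2 and 12. Ketone 2 comes from commercial acetophenone 1 by bromination para to the hydroxyl. Ketone 12 comes from 1-chloro-3,5-dimethoxybenzene 10 by acylation and chelation-controlled demethylation through 11. Boronic acid 6 is the mesylate of 5, and styrene 28 is made from 4-ethenylphenyl acetate 26.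

## Roads not taken

**Alternative 1:** The cut is the benzene ring A itself, closed at C3a–C4 by aldol folding of a polyketide chain. Unmasking of dioxinone A1 in hot methanol and aldol condensation–aromatisation of the open chain would give resorcylate A2 with the E-styryl arm in place. Its merit is real: the 1,3,5-pattern that resists electrophilic substitution is built from scratch under mild conditions, and no coupling at the hindered C4 is needed. On that point it is better than the chosen plan, which depends on a Heck reaction at a hindered chloride (step 15). Its weakness is what remains afterwards. A2 holds none of the four stereocentres and neither dihydrofuran. Its ester carbon sits where C3 must carry ring C, its two phenols must be told apart, and the acid-sensitive stilbene is present from the first step. The chosen plan sets against it a key step that delivers ring, stereocentre and C3 handle together, and is used twice.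

**Alternative 2:** The cut is benzo ring C (C3a'–C7a' and C6'–C7'). Under (Ph3P)AuNTf2, a monovalent gold catalyst, the furan and the ethynyl ether of A3 would cycloisomerise with oxygen transfer to C7' to give phenol A4. This forms two rings and two C–C bonds in one step and frees the C7' hydroxyl without a demethylation. In both respects it beats the chosen key step, which forms one ring and one bond. The weak points are several. Both stereocentres must already be set in acyclic A3. The ynol ether of a secondary benzylic alcohol is prone to ionisation and sigmatropic loss under cationic gold. The phenol synthesis with oxygen directly on the alkyne has little support. The C5' handle of A4 is a hydroxymethyl carbon, so the whole of ring A with its two stereocentres would have to be built late from that carbon. The chosen plan answers with a contraction of a known type on a substrate three steps from commercial material, catalytic absolute control, and the same treatment for both halves.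

**Alternative 3:** The cut is ring A and its dihydrofuran together (C3a–C7a, C6–C7, C5–C6). Ring opening of cyclobutenone A5 to a vinylketene, addition to the tethered ethynyl ether, four-electron opening and six-electron closure (Danheiser benzannulation) would give A6, the hexa-O-methyl ether of the target with the C6 hydroxyl free. This is the most convergent plan and wins on rings and bonds per step (two rings, three bonds), and it frees one phenol selectively. The difficulty is the precursor. A5 must already contain all four stereocentres, ring C and the stilbene, next to a strained enone and a benzylic ynol ether. The acyclic C2/C3 pair has no ring to relay from. The stilbene is exposed to light or heat and to a ketene, and a failure costs the most advanced material. Six methyl ethers must then be cleaved with the stilbene in place and with electron-rich aryl groups on C2 and C2', the situation the chosen protecting-group plan is built to avoid. The chosen plan has a lower yield of bonds in its key step but tests it early, on cheap material.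

Key step: step 5

## Route

Assumption: (S)-t-BuPyOx is taken to direct aryl transfer to the face of the chromone that gives the 2R flavanone (the sense it shows with cyclic enones) and (R)-t-BuPyOx the 2S flavanone. If the sense were opposite, the two ligand enantiomers would be exchanged between steps 4 and 8.

Step 1
Reactants: 1 1-(2-hydroxy-3-methoxyphenyl)ethanone
Product: 2 1-(5-bromo-2-hydroxy-3-methoxyphenyl)ethanone
Conditions: NBS, MeCN, 0 °C to rt
Reagents that add atoms: N-bromosuccinimide, O=C1CCC(=O)N1Br
Why: Electrophilic aromatic bromination; the position para to the phenol is the only one activated by the hydroxyl and still open, and it is also meta to the acetyl group.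

Step 2
Reactants: 2 1-(5-bromo-2-hydroxy-3-methoxyphenyl)ethanone
Product: 4 6-bromo-8-methoxy-4H-chromen-4-one, via dimethylamino enone 3 (not isolated)
Conditions: Me2NCH(OMe)2, toluene, 100 °C; then conc. HCl, CH2Cl2, 40 °C
Reagents that add atoms: N,N-dimethylformamide dimethyl acetal, COC(OC)N(C)C
Why: Condensation of the methyl ketone with the amide acetal gives the enaminone, and acid then closes the pyranone by intramolecular oxa-Michael addition and loss of dimethylamine (standard chromone synthesis).

Step 3
Reactants: 5 (4-hydroxyphenyl)boronic acid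
Product: 6 [4-(methylsulfonyloxy)phenyl]boronic acid
Conditions: MsCl, Et3N, THF, 0 °C to rt; 1 M HCl work-up
Reagents that add atoms: methanesulfonyl chloride, CS(=O)(=O)Cl
Why: O-Sulfonylation of the phenol; any mixed boron–sulfonic anhydride or boroxine is hydrolysed back to the boronic acid in the acidic work-up.

Step 4
Reactants: 4 6-bromo-8-methoxy-4H-chromen-4-one; 6 [4-(methylsulfonyloxy)phenyl]boronic acid
Product: 7 (2R)-6-bromo-8-methoxy-2-[4-(methylsulfonyloxy)phenyl]-2,3-dihydro-4H-chromen-4-one
Conditions: Pd(OCOCF3)2 (5 mol %), (S)-t-BuPyOx (6 mol %), NH4PF6, H2O, ClCH2CH2Cl, 60 °C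
Reagents that add atoms: none
Why: Enantioselective conjugate addition of an arylboronic acid to a chromone under a cationic divalent palladium–pyridine-oxazoline catalyst; the aryl–palladium species adds to C2 on the face set by the ligand, which fixes C2 as R, and water protonates the enolate. The divalent palladium catalyst does not insert into the C–Br bond.

Step 5
Reactants: 7 (2R)-6-bromo-8-methoxy-2-[4-(methylsulfonyloxy)phenyl]-2,3-dihydro-4H-chromen-4-one
Product: 9 methyl (2R,3R)-5-bromo-7-methoxy-2-[4-(methylsulfonyloxy)phenyl]-2,3-dihydro-1-benzofuran-3-carboxylate, via methyl enol ether 8 (not isolated)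
Conditions: PhI(OAc)2, H2SO4, HC(OMe)3, 0 °C to rt; aq. NaHCO3
Reagents that add atoms: trimethyl orthoformate, COC(OC)OC; water (work-up), O
Why: In HC(OMe)3/H2SO4 the ketone becomes its dimethyl ketal and enol ether 8, which attacks the protonated aryliodine diacetate at C3 on the face anti to the equatorial C2 aryl group while methanol recaptures C4 as the ketal. Iodobenzene then leaves C3 with help from the antiperiplanar C4–C4a bond: ring carbon C4a shifts from C4 to C3, which makes C3'–C3a' of the product, and the dioxocarbenium ion left behind ends as the methyl ester. The closest known reaction is the trivalent-iodine (or thallium trinitrate) oxidative ring contraction of flavanones to methyl trans-2-aryl-2,3-dihydrobenzofuran-3-carboxylates, a case of the oxidative 1,2-aryl shift of aryl ketones to arylacetic esters. The dihydrofuran is thus closed by ring contraction through a 1,2-shift and not by a cyclisation. C2' is carried over from 7 and controls the new centre C3': the iodane sits trans-diequatorial to the aryl group and the shift inverts C3, which places the ester trans, and the epimerisable ester would in any case settle as the trans isomer. The step needs the ring carbon to migrate in preference to the C2 aryl group (isoflavone pathway) and to simple elimination (flavone); the methanesulfonate makes the C2 aryl group a poor migrating group, while the ring oxygen ortho to C4a and the ketal oxygens favour the ring shift. The bromine blocks the position para to the ring oxygen against the oxidant, and the methyl ether and the sulfonate are inert to the acid.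

Step 6
Reactants: 10 1-chloro-3,5-dimethoxybenzene
Product: 12 1-(2-chloro-6-hydroxy-4-methoxyphenyl)ethanone, via dimethoxy ketone 11 (not isolated)
Conditions: AcCl, AlCl3 (3 equiv), CH2Cl2, 0 °C to 40 °C; aq. HCl
Reagents that add atoms: acetyl chloride, CC(=O)Cl
Why: Friedel–Crafts acylation at the carbon para to one methoxyl and flanked by chlorine and the other methoxyl, followed in the same flask by AlCl3-mediated cleavage of the methoxyl chelated to the new carbonyl group. The non-chelated ether should remain.

Step 7
Reactants: 12 1-(2-chloro-6-hydroxy-4-methoxyphenyl)ethanone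
Product: 14 5-chloro-7-methoxy-4H-chromen-4-one, via dimethylamino enone 13 (not isolated)
Conditions: Me2NCH(OMe)2, toluene, 100 °C; then conc. HCl, CH2Cl2, 40 °C
Reagents that add atoms: N,N-dimethylformamide dimethyl acetal, COC(OC)N(C)C
Why: Same enaminone formation and acid-promoted oxa-Michael ring closure as in step 2; the methyl group of the hindered ketone remains accessible.

Step 8
Reactants: 14 5-chloro-7-methoxy-4H-chromen-4-one; 6 [4-(methylsulfonyloxy)phenyl]boronic acid
Product: 15 (2S)-5-chloro-7-methoxy-2-[4-(methylsulfonyloxy)phenyl]-2,3-dihydro-4H-chromen-4-one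
Conditions: Pd(OCOCF3)2 (5 mol %), (R)-t-BuPyOx (6 mol %), NH4PF6, H2O, ClCH2CH2Cl, 60 °C
Reagents that add atoms: none
Why: Same enantioselective palladium-catalysed conjugate addition as in step 4, with the mirror-image ligand, which sets C2 as S. The C–Cl bond is inert to divalent palladium.

Step 9
Reactants: 15 (2S)-5-chloro-7-methoxy-2-[4-(methylsulfonyloxy)phenyl]-2,3-dihydro-4H-chromen-4-one
Product: 17 methyl (2S,3S)-4-chloro-6-methoxy-2-[4-(methylsulfonyloxy)phenyl]-2,3-dihydro-1-benzofuran-3-carboxylate, via methyl enol ether 16 (not isolated)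
Conditions: PhI(OAc)2, H2SO4, HC(OMe)3, 0 °C to rt; aq. NaHCO3
Reagents that add atoms: trimethyl orthoformate, COC(OC)OC; water (work-up), O
Why: Second use of the oxidative flavanone ring contraction of step 5; the migrating ring carbon is here activated by the ortho ring oxygen and the para methoxyl. C3 is set trans to the C2 aryl group by the same anti addition of the iodane and inversion in the 1,2-shift.

Step 10
Reactants: 17 methyl (2S,3S)-4-chloro-6-methoxy-2-[4-(methylsulfonyloxy)phenyl]-2,3-dihydro-1-benzofuran-3-carboxylate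
Product: 18 (2S,3S)-4-chloro-6-methoxy-2-[4-(methylsulfonyloxy)phenyl]-2,3-dihydro-1-benzofuran-3-carboxylic acid
Conditions: LiOH·H2O, THF/H2O, 0 °C to rt; aq. HCl
Reagents that add atoms: lithium hydroxide, [Li+].[OH-]
Why: Ester saponification; the trans acid is the stable epimer, ring opening of the enolate is stereoelectronically disfavoured, and aryl methanesulfonates should withstand hydroxide at room temperature.

Step 11
Reactants: 18 (2S,3S)-4-chloro-6-methoxy-2-[4-(methylsulfonyloxy)phenyl]-2,3-dihydro-1-benzofuran-3-carboxylic acid; 9 methyl (2R,3R)-5-bromo-7-methoxy-2-[4-(methylsulfonyloxy)phenyl]-2,3-dihydro-1-benzofuran-3-carboxylate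
Product: 19 methyl (2R,3R)-5-[(2S,3S)-4-chloro-6-methoxy-2-[4-(methylsulfonyloxy)phenyl]-2,3-dihydro-1-benzofuran-3-yl]-7-methoxy-2-[4-(methylsulfonyloxy)phenyl]-2,3-dihydro-1-benzofuran-3-carboxylate
Conditions: Ir[dF(CF3)ppy]2(dtbbpy)PF6 (2 mol %), NiCl2·glyme (10 mol %), dtbbpy (15 mol %), Cs2CO3, DMF, blue LEDs, rt
Reagents that add atoms: none
Why: Decarboxylative arylation of a secondary benzylic carboxylic acid with an aryl bromide under combined photoredox and nickel catalysis: the photo-excited iridium complex oxidises the carboxylate, the C3 radical formed on loss of CO2 is captured by the aryl–nickel species from 9, and reductive elimination forms C3–C5'. The planar radical is arylated anti to the C2 aryl group, which sets C3 trans (S). The C–Cl bond and the sulfonates should not compete with the C–Br bond for nickel at room temperature.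

Step 12
Reactants: 19 methyl (2R,3R)-5-[(2S,3S)-4-chloro-6-methoxy-2-[4-(methylsulfonyloxy)phenyl]-2,3-dihydro-1-benzofuran-3-yl]-7-methoxy-2-[4-(methylsulfonyloxy)phenyl]-2,3-dihydro-1-benzofuran-3-carboxylate
Product: 20 (2R,3R)-5-[(2S,3S)-4-chloro-6-methoxy-2-[4-(methylsulfonyloxy)phenyl]-2,3-dihydro-1-benzofuran-3-yl]-7-methoxy-2-[4-(methylsulfonyloxy)phenyl]-2,3-dihydro-1-benzofuran-3-carboxylic acid
Conditions: LiOH·H2O, THF/MeOH/H2O, rt; aq. HCl
Reagents that add atoms: lithium hydroxide, [Li+].[OH-]
Why: Ester saponification as in step 10; the diarylmethine hydrogen at C3 is not acidic enough to be touched.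

Step 13
Reactants: 20 (2R,3R)-5-[(2S,3S)-4-chloro-6-methoxy-2-[4-(methylsulfonyloxy)phenyl]-2,3-dihydro-1-benzofuran-3-yl]-7-methoxy-2-[4-(methylsulfonyloxy)phenyl]-2,3-dihydro-1-benzofuran-3-carboxylic acid; 21 1-bromo-3,5-dimethoxybenzene
Product: 25 4-[(2S,3S)-4-chloro-3-[(2R,3R)-3-(3,5-dimethoxyphenyl)-7-methoxy-2-[4-(methylsulfonyloxy)phenyl]-2,3-dihydro-1-benzofuran-5-yl]-6-methoxy-2,3-dihydro-1-benzofuran-2-yl]phenyl methanesulfonate, via N-acyloxyphthalimide 22 (not isolated), via aryl Grignard reagent 23 (not isolated), via arylzinc chloride 24 (not isolated)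
Conditions: N-hydroxyphthalimide, DIC, DMAP (cat.), CH2Cl2, rt; then NiCl2·glyme (20 mol %), dtbbpy (40 mol %), ArZnCl·LiCl (3 equiv; from 21, Mg, LiCl, THF, then ZnCl2), THF/DMF, rt
Reagents that add atoms: none
Why: Nickel-catalysed decarboxylative Negishi-type arylation of a secondary redox-active ester: electron transfer from an aryl–nickel species fragments 22 to CO2, phthalimide anion and the C3' radical, which recombines with nickel and is arylated. The aryl group enters anti to the C2' aryl group, which sets C3' trans (R). No C–Br bond remains at this stage, and the hindered C–Cl bond and the sulfonates should be inert under bipyridine–nickel at room temperature.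

Step 14
Reactants: 26 4-ethenylphenyl acetate
Product: 28 4-ethenylphenyl methanesulfonate, via 4-ethenylphenol 27 (not isolated)
Conditions: K2CO3 (cat.), MeOH, 0 °C, BHT; concentrate; then MsCl, Et3N, CH2Cl2, 0 °C
Reagents that add atoms: methanesulfonyl chloride, CS(=O)(=O)Cl
Why: Base-catalysed methanolysis of the aryl acetate and O-sulfonylation of the phenol without isolating the polymerisation-prone vinylphenol.

Step 15
Reactants: 25 4-[(2S,3S)-4-chloro-3-[(2R,3R)-3-(3,5-dimethoxyphenyl)-7-methoxy-2-[4-(methylsulfonyloxy)phenyl]-2,3-dihydro-1-benzofuran-5-yl]-6-methoxy-2,3-dihydro-1-benzofuran-2-yl]phenyl methanesulfonate; 28 4-ethenylphenyl methanesulfonate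
Product: 29 4-[(E)-2-[(2S,3S)-3-[(2R,3R)-3-(3,5-dimethoxyphenyl)-7-methoxy-2-[4-(methylsulfonyloxy)phenyl]-2,3-dihydro-1-benzofuran-5-yl]-6-methoxy-2-[4-(methylsulfonyloxy)phenyl]-2,3-dihydro-1-benzofuran-4-yl]ethenyl]phenyl methanesulfonate
Conditions: Pd2(dba)3 (2.5 mol %), [HP(t-Bu)3]BF4 (10 mol %), Cy2NMe, 1,4-dioxane, 110 °C
Reagents that add atoms: none
Why: Mizoroki–Heck reaction of an aryl chloride with a styrene under a bulky trialkylphosphine–palladium catalyst, which gives the E-stilbene by syn insertion and syn β-hydride elimination. The chlorine is meta to both ring oxygens and so not deactivated, and this ligand prefers C–Cl bonds over aryl sulfonates.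

Step 16
Reactants: 29 4-[(E)-2-[(2S,3S)-3-[(2R,3R)-3-(3,5-dimethoxyphenyl)-7-methoxy-2-[4-(methylsulfonyloxy)phenyl]-2,3-dihydro-1-benzofuran-5-yl]-6-methoxy-2-[4-(methylsulfonyloxy)phenyl]-2,3-dihydro-1-benzofuran-4-yl]ethenyl]phenyl methanesulfonate
Product: 30 4-[(E)-2-[(2S,3S)-3-[(2R,3R)-3-(3,5-dihydroxyphenyl)-7-hydroxy-2-[4-(methylsulfonyloxy)phenyl]-2,3-dihydro-1-benzofuran-5-yl]-6-hydroxy-2-[4-(methylsulfonyloxy)phenyl]-2,3-dihydro-1-benzofuran-4-yl]ethenyl]phenyl methanesulfonate
Conditions: BBr3, CH2Cl2, −78 °C to 0 °C; aq. NaHCO3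
Reagents that add atoms: none
Why: Lewis-acid cleavage of the four aryl methyl ethers; aryl sulfonates are stable to BBr3. All three para-oxygenated aryl groups are electron-poor sulfonates, so ionisation of the benzylic C2–O and C2'–O bonds and protonation of the stilbene should be suppressed.

Step 17
Reactants: 30 4-[(E)-2-[(2S,3S)-3-[(2R,3R)-3-(3,5-dihydroxyphenyl)-7-hydroxy-2-[4-(methylsulfonyloxy)phenyl]-2,3-dihydro-1-benzofuran-5-yl]-6-hydroxy-2-[4-(methylsulfonyloxy)phenyl]-2,3-dihydro-1-benzofuran-4-yl]ethenyl]phenyl methanesulfonate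
Product: 31 5-[(2R,3R)-7-hydroxy-5-[(2S,3S)-6-hydroxy-2-(4-hydroxyphenyl)-4-[(E)-2-(4-hydroxyphenyl)ethenyl]-2,3-dihydro-1-benzofuran-3-yl]-2-(4-hydroxyphenyl)-2,3-dihydro-1-benzofuran-3-yl]benzene-1,3-diol
Conditions: KOH, MeOH/H2O (degassed), 60 °C, argon; then aq. HCl to pH 5
Reagents that add atoms: none
Why: Hydroxide cleavage of the three aryl methanesulfonates at sulfur. Any reversible opening of the dihydrofurans through the para-phenoxides can only return the trans rings, because C3 and C3' are untouched and trans is the stable arrangement.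

## Compound list

1 | 1-(2-hydroxy-3-methoxyphenyl)ethanone | CC(=O)c1cccc(OC)c1O | starting material
2 | 1-(5-bromo-2-hydroxy-3-methoxyphenyl)ethanone | CC(=O)c1cc(Br)cc(OC)c1O | intermediate
3 | (E)-1-(5-bromo-2-hydroxy-3-methoxyphenyl)-3-(dimethylamino)prop-2-en-1-one | CN(C)/C=C/C(=O)c1cc(Br)cc(OC)c1O | intermediate (not isolated)
4 | 6-bromo-8-methoxy-4H-chromen-4-one | O=c1ccoc2c(OC)cc(Br)cc12 | intermediate
5 | (4-hydroxyphenyl)boronic acid | OB(O)c1ccc(O)cc1 | starting material
6 | [4-(methylsulfonyloxy)phenyl]boronic acid | CS(=O)(=O)Oc1ccc(B(O)O)cc1 | intermediate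
7 | (2R)-6-bromo-8-methoxy-2-[4-(methylsulfonyloxy)phenyl]-2,3-dihydro-4H-chromen-4-one | O=C1C[C@H](c2ccc(OS(C)(=O)=O)cc2)Oc2c(OC)cc(Br)cc12 | intermediate
8 | (2R)-6-bromo-4,8-dimethoxy-2-[4-(methylsulfonyloxy)phenyl]-2H-chromene | COC1=C[C@H](c2ccc(OS(C)(=O)=O)cc2)Oc2c(OC)cc(Br)cc12 | intermediate (not isolated)
9 | methyl (2R,3R)-5-bromo-7-methoxy-2-[4-(methylsulfonyloxy)phenyl]-2,3-dihydro-1-benzofuran-3-carboxylate | Brc1cc(OC)c2c(c1)[C@@H](C(=O)OC)[C@H](c1ccc(OS(C)(=O)=O)cc1)O2 | intermediate
10 | 1-chloro-3,5-dimethoxybenzene | COc1cc(Cl)cc(OC)c1 | starting material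
11 | 1-(2-chloro-4,6-dimethoxyphenyl)ethanone | CC(=O)c1c(Cl)cc(OC)cc1OC | intermediate (not isolated)
12 | 1-(2-chloro-6-hydroxy-4-methoxyphenyl)ethanone | CC(=O)c1c(Cl)cc(OC)cc1O | intermediate
13 | (E)-1-(2-chloro-6-hydroxy-4-methoxyphenyl)-3-(dimethylamino)prop-2-en-1-one | CN(C)/C=C/C(=O)c1c(Cl)cc(OC)cc1O | intermediate (not isolated)
14 | 5-chloro-7-methoxy-4H-chromen-4-one | O=c1ccoc2cc(OC)cc(Cl)c12 | intermediate
15 | (2S)-5-chloro-7-methoxy-2-[4-(methylsulfonyloxy)phenyl]-2,3-dihydro-4H-chromen-4-one | O=C1C[C@@H](c2ccc(OS(C)(=O)=O)cc2)Oc2cc(OC)cc(Cl)c12 | intermediate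
16 | (2S)-5-chloro-4,7-dimethoxy-2-[4-(methylsulfonyloxy)phenyl]-2H-chromene | COC1=C[C@@H](c2ccc(OS(C)(=O)=O)cc2)Oc2cc(OC)cc(Cl)c12 | intermediate (not isolated)
17 | methyl (2S,3S)-4-chloro-6-methoxy-2-[4-(methylsulfonyloxy)phenyl]-2,3-dihydro-1-benzofuran-3-carboxylate | Clc1cc(OC)cc2c1[C@H](C(=O)OC)[C@@H](c1ccc(OS(C)(=O)=O)cc1)O2 | intermediate
18 | (2S,3S)-4-chloro-6-methoxy-2-[4-(methylsulfonyloxy)phenyl]-2,3-dihydro-1-benzofuran-3-carboxylic acid | Clc1cc(OC)cc2c1[C@H](C(=O)O)[C@@H](c1ccc(OS(C)(=O)=O)cc1)O2 | intermediate
19 | methyl (2R,3R)-5-[(2S,3S)-4-chloro-6-methoxy-2-[4-(methylsulfonyloxy)phenyl]-2,3-dihydro-1-benzofuran-3-yl]-7-methoxy-2-[4-(methylsulfonyloxy)phenyl]-2,3-dihydro-1-benzofuran-3-carboxylate | Clc1cc(OC)cc2c1[C@H](c1cc(OC)c3c(c1)[C@@H](C(=O)OC)[C@H](c1ccc(OS(C)(=O)=O)cc1)O3)[C@@H](c1ccc(OS(C)(=O)=O)cc1)O2 | intermediate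
20 | (2R,3R)-5-[(2S,3S)-4-chloro-6-methoxy-2-[4-(methylsulfonyloxy)phenyl]-2,3-dihydro-1-benzofuran-3-yl]-7-methoxy-2-[4-(methylsulfonyloxy)phenyl]-2,3-dihydro-1-benzofuran-3-carboxylic acid | Clc1cc(OC)cc2c1[C@H](c1cc(OC)c3c(c1)[C@@H](C(=O)O)[C@H](c1ccc(OS(C)(=O)=O)cc1)O3)[C@@H](c1ccc(OS(C)(=O)=O)cc1)O2 | intermediate
21 | 1-bromo-3,5-dimethoxybenzene | COc1cc(Br)cc(OC)c1 | starting material
22 | 1,3-dioxoisoindolin-2-yl (2R,3R)-5-[(2S,3S)-4-chloro-6-methoxy-2-[4-(methylsulfonyloxy)phenyl]-2,3-dihydro-1-benzofuran-3-yl]-7-methoxy-2-[4-(methylsulfonyloxy)phenyl]-2,3-dihydro-1-benzofuran-3-carboxylate | Clc1cc(OC)cc2c1[C@H](c1cc(OC)c3c(c1)[C@@H](C(=O)ON1C(=O)c4ccccc4C1=O)[C@H](c1ccc(OS(C)(=O)=O)cc1)O3)[C@@H](c1ccc(OS(C)(=O)=O)cc1)O2 | intermediate (not isolated)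
23 | (3,5-dimethoxyphenyl)magnesium bromide | COc1cc([Mg]Br)cc(OC)c1 | intermediate (not isolated)
24 | chloro(3,5-dimethoxyphenyl)zinc | COc1cc([Zn]Cl)cc(OC)c1 | intermediate (not isolated)
25 | 4-[(2S,3S)-4-chloro-3-[(2R,3R)-3-(3,5-dimethoxyphenyl)-7-methoxy-2-[4-(methylsulfonyloxy)phenyl]-2,3-dihydro-1-benzofuran-5-yl]-6-methoxy-2,3-dihydro-1-benzofuran-2-yl]phenyl methanesulfonate | Clc1cc(OC)cc2c1[C@H](c1cc(OC)c3c(c1)[C@@H](c1cc(OC)cc(OC)c1)[C@H](c1ccc(OS(C)(=O)=O)cc1)O3)[C@@H](c1ccc(OS(C)(=O)=O)cc1)O2 | intermediate
26 | 4-ethenylphenyl acetate | CC(=O)Oc1ccc(C=C)cc1 | starting material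
27 | 4-ethenylphenol | Oc1ccc(C=C)cc1 | intermediate (not isolated)
28 | 4-ethenylphenyl methanesulfonate | CS(=O)(=O)Oc1ccc(C=C)cc1 | intermediate
29 | 4-[(E)-2-[(2S,3S)-3-[(2R,3R)-3-(3,5-dimethoxyphenyl)-7-methoxy-2-[4-(methylsulfonyloxy)phenyl]-2,3-dihydro-1-benzofuran-5-yl]-6-methoxy-2-[4-(methylsulfonyloxy)phenyl]-2,3-dihydro-1-benzofuran-4-yl]ethenyl]phenyl methanesulfonate | CS(=O)(=O)Oc1ccc(/C=C/c2cc(OC)cc3c2[C@H](c2cc(OC)c4c(c2)[C@@H](c2cc(OC)cc(OC)c2)[C@H](c2ccc(OS(C)(=O)=O)cc2)O4)[C@@H](c2ccc(OS(C)(=O)=O)cc2)O3)cc1 | intermediate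
30 | 4-[(E)-2-[(2S,3S)-3-[(2R,3R)-3-(3,5-dihydroxyphenyl)-7-hydroxy-2-[4-(methylsulfonyloxy)phenyl]-2,3-dihydro-1-benzofuran-5-yl]-6-hydroxy-2-[4-(methylsulfonyloxy)phenyl]-2,3-dihydro-1-benzofuran-4-yl]ethenyl]phenyl methanesulfonate | CS(=O)(=O)Oc1ccc(/C=C/c2cc(O)cc3c2[C@H](c2cc(O)c4c(c2)[C@@H](c2cc(O)cc(O)c2)[C@H](c2ccc(OS(C)(=O)=O)cc2)O4)[C@@H](c2ccc(OS(C)(=O)=O)cc2)O3)cc1 | intermediate
31 | 5-[(2R,3R)-7-hydroxy-5-[(2S,3S)-6-hydroxy-2-(4-hydroxyphenyl)-4-[(E)-2-(4-hydroxyphenyl)ethenyl]-2,3-dihydro-1-benzofuran-3-yl]-2-(4-hydroxyphenyl)-2,3-dihydro-1-benzofuran-3-yl]benzene-1,3-diol | Oc1ccc(/C=C/c2cc(O)cc3c2[C@H](c2cc(O)c4c(c2)[C@@H](c2cc(O)cc(O)c2)[C@H](c2ccc(O)cc2)O4)[C@@H](c2ccc(O)cc2)O3)cc1 | target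

## Step count and risk

Total step count: 17. Longest linear sequence: 11 steps (from 10 through steps 6 to 13 and 15 to 17).

**Step 5 (key step).** The likeliest failures are migration of the C2 aryl group in place of the ring carbon (which leads towards the isoflavone), elimination from the C3 iodane to the flavone, and partial racemisation by acid-induced opening of the pyranone before ketalisation. The sulfonate is meant to suppress the first, but the ring carbon carries only meta substituents besides the ortho ring oxygen and is not a strongly activated migrating group.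
Fallback: the same C3'–C3a' bond would be made by a Wolff rearrangement, setting out from 7 and returning at 9. Condensation of 7 with Me2NCH(OMe)2 would give (2S,3E)-6-bromo-3-[(dimethylamino)methylidene]-8-methoxy-2-[4-(methylsulfonyloxy)phenyl]-2,3-dihydro-4H-chromen-4-one F1. Diazo transfer with tosyl azide would give (2S)-6-bromo-3-diazo-8-methoxy-2-[4-(methylsulfonyloxy)phenyl]-2,3-dihydro-4H-chromen-4-one F2. In both, the descriptor at C2 changes only because C3 now outranks the aryl group; the spatial arrangement is that of 7. Irradiation of F2 in methanol would contract the ring to 9 mixed with its cis epimer, methyl (2R,3S)-5-bromo-7-methoxy-2-[4-(methylsulfonyloxy)phenyl]-2,3-dihydro-1-benzofuran-3-carboxylate F3, and DBU would equilibrate F3 to 9.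

**Step 9.** Ketal and enol ether formation may be slowed by the chlorine peri to the carbonyl group, so that oxidation at C3 is incomplete or elimination to the flavone takes over. The electron-rich benzo ring may also be attacked by the oxidant.
Fallback: the Wolff sequence, which needs no ketal, setting out from 15 and returning at 17. It would run through (2R,3E)-5-chloro-3-[(dimethylamino)methylidene]-7-methoxy-2-[4-(methylsulfonyloxy)phenyl]-2,3-dihydro-4H-chromen-4-one F4, then (2R)-5-chloro-3-diazo-7-methoxy-2-[4-(methylsulfonyloxy)phenyl]-2,3-dihydro-4H-chromen-4-one F5, then photolysis in methanol to 17 and its cis epimer, methyl (2S,3R)-4-chloro-6-methoxy-2-[4-(methylsulfonyloxy)phenyl]-2,3-dihydro-1-benzofuran-3-carboxylate F6, which DBU would convert to 17.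

**Step 11.** Oxidative addition of the electron-rich bromide 9 to low-valent nickel may be slow. The hindered benzylic radical from 18 may then dimerise or be reduced before it is captured, and facial selectivity at C3 may suffer from the flanking chlorine.
Fallback: a reductive cross-electrophile coupling, setting out from 18 and 9 and returning at 19. Acid 18 would be converted with N-hydroxyphthalimide and DIC to 1,3-dioxoisoindolin-2-yl (2S,3S)-4-chloro-6-methoxy-2-[4-(methylsulfonyloxy)phenyl]-2,3-dihydro-1-benzofuran-3-carboxylate F7. Bromide 9 would be converted by copper-catalysed halogen exchange (CuI, NaI, trans-N,N'-dimethylcyclohexane-1,2-diamine, dioxane, 110 °C) to methyl (2R,3R)-5-iodo-7-methoxy-2-[4-(methylsulfonyloxy)phenyl]-2,3-dihydro-1-benzofuran-3-carboxylate F8. The two would then be joined with NiBr2·glyme, dtbbpy and zinc dust in DMA.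

**Step 15.** Oxidative addition at the chloride next to the bulky C3 substituent may be too slow at a temperature the substrate tolerates. Insertion may also give some 1,1-diarylethene, or the styrene may polymerise.
Fallback: two steps, setting out from 25 and returning at 29. Suzuki–Miyaura coupling of 25 with potassium vinyltrifluoroborate (Pd(OAc)2, XPhos, Cs2CO3, THF/H2O) would give 4-[(2S,3S)-3-[(2R,3R)-3-(3,5-dimethoxyphenyl)-7-methoxy-2-[4-(methylsulfonyloxy)phenyl]-2,3-dihydro-1-benzofuran-5-yl]-4-ethenyl-6-methoxy-2,3-dihydro-1-benzofuran-2-yl]phenyl methanesulfonate F9. Olefin cross-metathesis of F9 with an excess of 28 (second-generation Grubbs catalyst, CH2Cl2, 40 °C) would then give the E-stilbene 29.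

**Step 16.** Cleavage of four ethers may be incomplete at the low temperature needed to protect the alkene. Hydrogen bromide formed on the way may still protonate the stilbene and start cyclisation onto ring C, or the benzylic ether bonds may open.
Fallback: change the order so that no alkene meets the Lewis acid, setting out from 25 and returning at 30. BBr3 would convert 25 to 4-[(2S,3S)-4-chloro-3-[(2R,3R)-3-(3,5-dihydroxyphenyl)-7-hydroxy-2-[4-(methylsulfonyloxy)phenyl]-2,3-dihydro-1-benzofuran-5-yl]-6-hydroxy-2,3-dihydro-1-benzofuran-2-yl]phenyl methanesulfonate F10, and the Heck reaction of F10 with 28 under the conditions of step 15 would give 30.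

## Further compounds

F1 | step 5 | (2S,3E)-6-bromo-3-[(dimethylamino)methylidene]-8-methoxy-2-[4-(methylsulfonyloxy)phenyl]-2,3-dihydro-4H-chromen-4-one | O=C1/C(=C/N(C)C)[C@H](c2ccc(OS(C)(=O)=O)cc2)Oc2c(OC)cc(Br)cc12
F2 | step 5 | (2S)-6-bromo-3-diazo-8-methoxy-2-[4-(methylsulfonyloxy)phenyl]-2,3-dihydro-4H-chromen-4-one | O=C1C(=[N+]=[N-])[C@H](c2ccc(OS(C)(=O)=O)cc2)Oc2c(OC)cc(Br)cc12
F3 | step 5 | methyl (2R,3S)-5-bromo-7-methoxy-2-[4-(methylsulfonyloxy)phenyl]-2,3-dihydro-1-benzofuran-3-carboxylate | Brc1cc(OC)c2c(c1)[C@H](C(=O)OC)[C@H](c1ccc(OS(C)(=O)=O)cc1)O2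
F4 | step 9 | (2R,3E)-5-chloro-3-[(dimethylamino)methylidene]-7-methoxy-2-[4-(methylsulfonyloxy)phenyl]-2,3-dihydro-4H-chromen-4-one | O=C1/C(=C/N(C)C)[C@@H](c2ccc(OS(C)(=O)=O)cc2)Oc2cc(OC)cc(Cl)c12
F5 | step 9 | (2R)-5-chloro-3-diazo-7-methoxy-2-[4-(methylsulfonyloxy)phenyl]-2,3-dihydro-4H-chromen-4-one | O=C1C(=[N+]=[N-])[C@@H](c2ccc(OS(C)(=O)=O)cc2)Oc2cc(OC)cc(Cl)c12
F6 | step 9 | methyl (2S,3R)-4-chloro-6-methoxy-2-[4-(methylsulfonyloxy)phenyl]-2,3-dihydro-1-benzofuran-3-carboxylate | Clc1cc(OC)cc2c1[C@@H](C(=O)OC)[C@@H](c1ccc(OS(C)(=O)=O)cc1)O2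
F7 | step 11 | 1,3-dioxoisoindolin-2-yl (2S,3S)-4-chloro-6-methoxy-2-[4-(methylsulfonyloxy)phenyl]-2,3-dihydro-1-benzofuran-3-carboxylate | Clc1cc(OC)cc2c1[C@H](C(=O)ON1C(=O)c3ccccc3C1=O)[C@@H](c1ccc(OS(C)(=O)=O)cc1)O2
F8 | step 11 | methyl (2R,3R)-5-iodo-7-methoxy-2-[4-(methylsulfonyloxy)phenyl]-2,3-dihydro-1-benzofuran-3-carboxylate | Ic1cc(OC)c2c(c1)[C@@H](C(=O)OC)[C@H](c1ccc(OS(C)(=O)=O)cc1)O2
F9 | step 15 | 4-[(2S,3S)-3-[(2R,3R)-3-(3,5-dimethoxyphenyl)-7-methoxy-2-[4-(methylsulfonyloxy)phenyl]-2,3-dihydro-1-benzofuran-5-yl]-4-ethenyl-6-methoxy-2,3-dihydro-1-benzofuran-2-yl]phenyl methanesulfonate | C=Cc1cc(OC)cc2c1[C@H](c1cc(OC)c3c(c1)[C@@H](c1cc(OC)cc(OC)c1)[C@H](c1ccc(OS(C)(=O)=O)cc1)O3)[C@@H](c1ccc(OS(C)(=O)=O)cc1)O2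
F10 | step 16 | 4-[(2S,3S)-4-chloro-3-[(2R,3R)-3-(3,5-dihydroxyphenyl)-7-hydroxy-2-[4-(methylsulfonyloxy)phenyl]-2,3-dihydro-1-benzofuran-5-yl]-6-hydroxy-2,3-dihydro-1-benzofuran-2-yl]phenyl methanesulfonate | Clc1cc(O)cc2c1[C@H](c1cc(O)c3c(c1)[C@@H](c1cc(O)cc(O)c1)[C@H](c1ccc(OS(C)(=O)=O)cc1)O3)[C@@H](c1ccc(OS(C)(=O)=O)cc1)O2
A1 | alternative 1 | 6-[(E)-6-(4-methoxyphenyl)-2,4-dioxohex-5-en-1-yl]-2,2-dimethyl-4H-1,3-dioxin-4-one | CC1(C)OC(CC(=O)CC(=O)/C=C/c2ccc(OC)cc2)=CC(=O)O1
A2 | alternative 1 | methyl 2,4-dihydroxy-6-[(E)-2-(4-methoxyphenyl)ethenyl]benzoate | COC(=O)c1c(O)cc(O)cc1/C=C/c1ccc(OC)cc1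
A3 | alternative 2 | tert-butyl[[5-[(1S,2R)-1-(3,5-dimethoxyphenyl)-2-(ethynyloxy)-2-(4-methoxyphenyl)ethyl]furan-3-yl]methoxy]dimethylsilane | CC(C)(C)[Si](C)(C)OCc1coc(c1)[C@@H](c1cc(OC)cc(OC)c1)[C@H](c1ccc(OC)cc1)OC#C
A4 | alternative 2 | (2R,3R)-5-[(tert-butyldimethylsilyloxy)methyl]-3-(3,5-dimethoxyphenyl)-2-(4-methoxyphenyl)-2,3-dihydro-1-benzofuran-7-ol | CC(C)(C)[Si](C)(C)OCc1cc(O)c2c(c1)[C@@H](c1cc(OC)cc(OC)c1)[C@H](c1ccc(OC)cc1)O2
A5 | alternative 3 | 2-[(1S,2S)-1-[(2R,3R)-3-(3,5-dimethoxyphenyl)-7-methoxy-2-(4-methoxyphenyl)-2,3-dihydro-1-benzofuran-5-yl]-2-(ethynyloxy)-2-(4-methoxyphenyl)ethyl]-3-[(E)-2-(4-methoxyphenyl)ethenyl]cyclobut-2-en-1-one | COc1ccc(/C=C/C2=C(C(=O)C2)[C@H](c2cc(OC)c3c(c2)[C@@H](c2cc(OC)cc(OC)c2)[C@H](c2ccc(OC)cc2)O3)[C@@H](c2ccc(OC)cc2)OC#C)cc1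
A6 | alternative 3 | (2S,3S)-3-[(2R,3R)-3-(3,5-dimethoxyphenyl)-7-methoxy-2-(4-methoxyphenyl)-2,3-dihydro-1-benzofuran-5-yl]-2-(4-methoxyphenyl)-4-[(E)-2-(4-methoxyphenyl)ethenyl]-2,3-dihydro-1-benzofuran-6-ol | COc1ccc(/C=C/c2cc(O)cc3c2[C@H](c2cc(OC)c4c(c2)[C@@H](c2cc(OC)cc(OC)c2)[C@H](c2ccc(OC)cc2)O4)[C@@H](c2ccc(OC)cc2)O3)cc1
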